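Readings and results are simulated with made-up constants, and the scatter is random.

I had no constants, so I worked from the two earlier runs and left this note at the bench.

| setting | spring | noon | north-west | south-east | south-west | north |
|---|---|---|---|---|---|---|
| Q | 10 mM | 10 mM | 10 mM | 10 mM | 10 mM | 10 mM |
| J | 5 mM | 170 mM | 8.00 mM | 20.0 mM | 60.0 mM | 200 mM |
| D | 50 µM | 50 µM | 50 µM | 50 µM | 50 µM | 50 µM |
| remark | run made earlier | run made earlier |  |  |  |  |
| time |  |  | 1.5 h | 1.5 h | 1.5 h | 1.5 h |

- spring (time / min: Z / %, Q / %): 4.00: 0, 102.1; 6.00: 0, 101.3; 8.00: 0.7, 99.4; 12.0: 1.1, 99.2; 20.0: 2.1, 98.4; 30.0: 1.4, 98.8; 50.0: 4.0, 97.3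
- noon (time / min: Z / %, Q / %): 2.50: 10.5, 89.6; 6.00: 54.8, 43.1; 12.0: 100.1, 0; 20.0: 100.0, 1.7; 25.0: 99.4, 0.3; 40.0: 100.9, 1.2; 50.0: 99.0, 1.0

(scatter of a reading: 1 percentage point)

- the numbers in the tables scatter by 1 percentage point (one standard deviation)
- a step back or a flat step of under half a point counts as no turn
- a reading or a percentage of Z counts all its forms, free or not
- "hardly changes" means that all values lie within two and a half points (for a concentration: within two and a half percent of the largest)

1. amount of Z at the end, in percent of the Q charged for north-west, south-east, south-west, north, in this order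
2. how the row runs (falls, then rises / falls all the way / rises all the way / rises, then falls / hardly changes)

Each flask holds Q, J and D, stirred, and Z should start slowly, an induction period. In the noon run Z went from 10.5 % to 54.8 % while the time went from 2.50 min to 6.00 min, which gave a read exponent of 1.89, close to 2. I therefore let Z grow with the square of J times time, with Q and D held at the charges these flasks share:

full dose = 170 mM × 6.00 min / √54.8 % = 1380 mM·min

I call this the full dose, the product of J and time at which Z reaches the whole of the Q charged. The last spring reading, with J at 5 mM, gives 1250 mM·min; the full dose puts Z there at 3.29 % against the 4.0 % read, inside the scatter of 1 percentage point.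

Z at the end = (J × time / full dose)²

north-west: 27.3 %

time to full, south-east: 68.9 min

time to full, south-west: 23.0 min

time to full, north: 6.89 min

These use J at its charge, but south-east spends half of its J on the Q charged if one J goes with one Q, so it may only just finish within 1.5 h. Don't sample north-west early: at half the time the rule gives a quarter of its end value.

The forecast, from the same two runs, gave 15 %, 50 %, 99 % and 100 %, a row that rises all the way, with south-east “slowing as J is used”; my reckoning stood apart from it at north-west and south-east.

The flasks gave 23.9 %, 96.6 %, 100 % and 100 %, a row that rises all the way.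

    Q + J + X → Z + X, rate k1*[Q]*[J]*[X]/(1 + ([Q]/sat1)) (0.250 mM, k = 29000 M⁻² s⁻¹)
    J + D → X + G (k = 38.0 M⁻¹ h⁻¹)
    L ⇌ Z, rate k3*(cs3 - [Z]) while solid is left; crystals form when [Z] > cs3 (solubility = 8.40 mM, k = 50.0 h⁻¹)

South-east ended with 3.4 % of its Q and 52 % of its J, though its dose at the charge was 1800 mM·min, more than the full dose of 1380 mM·min. Put to south-east at 0.750 h, the full dose gives 42.7 % of Z, and that flask held 39.3 %.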